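**Retrosynthetic overview**
1. Feature: ring B is a 1,4-phenylene. Its C1 carries the ether oxygen to ring A (the catechol ring, at the carbon next to the two hydroxyls) and its C4 carries the CH2 of the two-carbon bridge to ring C. An oxygen donor para to a carbon that can be carried as an acyl group is the pattern produced by a 2-oxybutadiene and an ethynyl ketone.
2. 22 ⇒ tri-O-methyl ether 21 ⇒ aryl ketone 19 ⇒ cyclohexa-1,4-diene 18 ⇒ open aryloxydiene–ynone 17. One intramolecular [4+2] makes two C–C bonds of ring B and closes the 17-membered ring.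
3. 17 ⇒ bromo diene 12. The ynone arm is grown from the ring C bromide (Br/Li exchange, ethylene oxide, oxidation, ethynylation, oxidation) only after the diene is in place, because Cp2Ti=CH2 would also attack an alkyne, a free hydroxyl or a second carbonyl group.
4. 12 ⇒ acrylate 11 ⇒ phenol 9 ⇒ Wittig union of ring A salt 6 with the C–O–D aldehyde 3 (SNAr). Diimide replaces Pd/C so that the bromide survives.
5. Ring order: A, C and D are bought. Ring B and the macrocycle are formed together, last.

Key step: step 12

Remark: the target has no stereocentre and no configured double bond, so no stereocontrol is needed. The carbinol centres of 16 and 20 are racemic and are erased again.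

**Step 1**
Reactants: 1 2-bromo-6-methoxyphenol; 2 2-fluorobenzaldehyde
Product: 3 2-(2-bromo-6-methoxyphenoxy)benzaldehyde
Conditions: K2CO3, DMF, 130 °C
Reagents that add atoms: none
Why: Nucleophilic aromatic substitution by addition–elimination, in which the ortho formyl group stabilises the Meisenheimer adduct and fluoride leaves, while the unactivated C–Br bond of 1 is not touched.

**Step 2**
Reactants: 4 3-hydroxy-4,5-dimethoxybenzaldehyde
Product: 5 5-(hydroxymethyl)-2,3-dimethoxyphenol
Conditions: NaBH4, MeOH, 0 °C
Reagents that add atoms: none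
Why: Borohydride reduction of an aromatic aldehyde is fast at 0 °C and needs no protection of the phenol.

**Step 3**
Reactants: 5 5-(hydroxymethyl)-2,3-dimethoxyphenol
Product: 6 (3-hydroxy-4,5-dimethoxybenzyl)triphenylphosphonium bromide
Conditions: PPh3·HBr, MeCN, reflux
Reagents that add atoms: triphenylphosphine hydrobromide, [Br-].c1ccc(cc1)[PH+](c1ccccc1)c1ccccc1
Why: SN1-type substitution of an electron-rich benzylic alcohol (cation stabilised by the para methoxy group) by PPh3 should give the Wittig salt in one operation and leave the phenol free.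

**Step 4**
Reactants: 6 (3-hydroxy-4,5-dimethoxybenzyl)triphenylphosphonium bromide; 3 2-(2-bromo-6-methoxyphenoxy)benzaldehyde
Product: 8 5-{2-[2-(2-bromo-6-methoxyphenoxy)phenyl]ethenyl}-2,3-dimethoxyphenol (E/Z mixture), via phenoxide ylide 7 (not isolated)
Conditions: KOtBu (2.1 equiv), THF, 0 °C; then 3, 0 °C → rt; 1 M HCl to pH 5
Reagents that add atoms: potassium tert-butoxide, CC(C)(C)[O-].[K+] (potassium of 7 only)
Why: Wittig olefination in which one equivalent of base is spent on the phenol and the second forms the semistabilised benzylide that condenses with the non-enolisable aldehyde 3, the alkene geometry being irrelevant because step 5 saturates it.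

**Step 5**
Reactants: 8 bromostilbene phenol (E/Z mixture)
Product: 9 5-{2-[2-(2-bromo-6-methoxyphenoxy)phenyl]ethyl}-2,3-dimethoxyphenol
Conditions: TsNHNH2 (excess, in portions), NaOAc, DME/H2O, reflux
Reagents that add atoms: none
Why: Diimide reduction transfers H2 to the C=C bond through a concerted cyclic transition state and, unlike hydrogenation over Pd/C, cannot hydrogenolyse the aryl C–Br bond needed in step 8.

**Step 6**
Reactants: 9 bibenzyl bromophenol; 10 acryloyl chloride
Product: 11 5-{2-[2-(2-bromo-6-methoxyphenoxy)phenyl]ethyl}-2,3-dimethoxyphenyl prop-2-enoate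
Conditions: Et3N, CH2Cl2, 0 °C
Reagents that add atoms: none
Why: O-acylation of the only hydroxyl group of 9 by an acid chloride and an amine base is a standard esterification.

**Step 7**
Reactants: 11 aryl acrylate
Product: 12 1-bromo-2-(2-{2-[3-(buta-1,3-dien-2-yloxy)-4,5-dimethoxyphenyl]ethyl}phenoxy)-3-methoxybenzene
Conditions: Cp2TiMe2 (2.5 equiv), BHT (cat.), toluene, 70 °C, dark; hexane, filtration through basic Al2O3
Reagents that add atoms: dimethyltitanocene Cp2TiMe2, C[Ti+2]C.c1cc[cH-]c1.c1cc[cH-]c1
Why: Petasis methylenation (Cp2Ti=CH2 adds [2+2] to the ester C=O and cycloreverts to the enol ether) is known for aryl esters and for α,β-unsaturated esters, and it is placed here because 11 holds no alkyne, hydroxyl or second carbonyl group for the titanium carbene to attack.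

**Step 8**
Reactants: 12 bromo diene
Product: 14 2-[2-(2-{2-[3-(buta-1,3-dien-2-yloxy)-4,5-dimethoxyphenyl]ethyl}phenoxy)-3-methoxyphenyl]ethan-1-ol, via aryllithium 13 (not isolated)
Conditions: n-BuLi (1.05 equiv), THF, −78 °C, 15 min; ethylene oxide (5 equiv, THF solution), −78 → 0 °C; H2O
Reagents that add atoms: ethylene oxide, C1CO1; n-butyllithium, [Li]CCCC (lithium of 13 only)
Why: Bromine–lithium exchange next to an ether oxygen is complete within minutes at −78 °C, far faster than addition of butyllithium to the electron-rich diene, and the aryllithium opens ethylene oxide by SN2 attack to add both bridge carbons.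

**Step 9**
Reactants: 14 diene alcohol
Product: 15 [2-(2-{2-[3-(buta-1,3-dien-2-yloxy)-4,5-dimethoxyphenyl]ethyl}phenoxy)-3-methoxyphenyl]acetaldehyde
Conditions: Dess–Martin periodinane, NaHCO3, CH2Cl2, 0 °C → rt; used at once
Reagents that add atoms: none
Why: Dess–Martin oxidation under bicarbonate buffer stops at the aldehyde and stays neutral, so neither the acid-labile aryloxydiene nor the enolisable arylacetaldehyde should be harmed.

**Step 10**
Reactants: 15 diene aldehyde
Product: 16 1-[2-(2-{2-[3-(buta-1,3-dien-2-yloxy)-4,5-dimethoxyphenyl]ethyl}phenoxy)-3-methoxyphenyl]but-3-yn-2-ol (racemic)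
Conditions: HC≡CMgBr (0.5 M in THF), THF, −78 → 0 °C; pH 7 buffer
Reagents that add atoms: ethynylmagnesium bromide, C#C[Mg]Br
Why: 1,2-addition of a weakly basic alkynyl Grignard reagent outruns enolisation of the aldehyde, and the new carbinol centre is formed racemic and is erased in step 11.

**Step 11**
Reactants: 16 propargylic alcohol
Product: 17 1-[2-(2-{2-[3-(buta-1,3-dien-2-yloxy)-4,5-dimethoxyphenyl]ethyl}phenoxy)-3-methoxyphenyl]but-3-yn-2-one
Conditions: Dess–Martin periodinane, NaHCO3, CH2Cl2, 0 °C; short neutral silica plug; kept as a cold dilute CH2Cl2 solution and used the same day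
Reagents that add atoms: none
Why: Dess–Martin oxidation of a secondary propargylic alcohol to the ynone is mild and neutral, and it comes last so that diene and activated dienophile coexist only just before cyclisation.

**Step 12**
Reactants: 17 aryloxydiene–ynone
Product: 18 macrocyclic 4-aryloxycyclohexa-1,4-dien-1-yl ketone (ring B as the 1,4-diene, its C1 bonded to the ring A oxygen, its C4 bonded to C=O; CH2 between C=O and ring C; three OMe)
Conditions: Me2AlCl (3 equiv), CH2Cl2, −20 °C → rt, 17 added by syringe pump over 10 h (final 1 mM); cold aq. potassium sodium tartrate; crude taken on directly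
Reagents that add atoms: none
Why: Me2AlCl binds the ynone oxygen, lowers the alkyne LUMO and scavenges adventitious water and acid, so the aryloxydiene adds in a concerted, asynchronous [4+2] cycloaddition in which diene C1 (the CH2 on the oxygen-bearing carbon) bonds to the terminal alkyne carbon and diene C4 bonds to the acyl-bearing alkyne carbon. The closest known reaction type is the type 2 intramolecular Diels–Alder reaction (tether on diene C2) in its macrocyclising form, combined with the established para-selective addition of 2-oxygenated butadienes to alkynyl ketones. Ring B closes as a six-membered carbocycle by the cycloaddition itself, and the 17-membered ring closes at the same moment as the long bridge of a bicyclo[13.2.2] framework, its thirteen-atom tether being long enough to span the 1,4-positions without strain. No stereocentre is formed, since the new ring holds only sp2 and CH2 carbons. The step needs para rather than meta orientation, which is secured by the oxygen donor on diene C2 (largest HOMO coefficient at C1) and the aluminium-bound acyl group (largest LUMO coefficient at the alkyne terminus), while the long tether imposes no opposing geometric bias. It also needs ring closure rather than oligomerisation, which slow addition into the promoter secures because free 17 never accumulates.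

**Step 13**
Reactants: 18 macrocyclic cyclohexadienyl ketone
Product: 19 macrocyclic aryl ketone (ring B now a 1,4-phenylene; ArB–C(=O)–CH2–ArC; three OMe)
Conditions: DDQ (1.1 equiv), toluene, rt
Reagents that add atoms: none
Why: DDQ dehydrogenation by hydride abstraction from a doubly allylic CH2 followed by proton loss is driven by aromatisation and is much faster than attack on the bibenzyl CH2 groups.

**Step 14**
Reactants: 19 macrocyclic aryl ketone
Product: 21 tri-O-methyl ether of the target, via benzylic carbinol 20 (not isolated)
Conditions: Et3SiH (5 equiv), CF3CO2H/CH2Cl2 1:1, 0 °C → 40 °C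
Reagents that add atoms: none
Why: Ionic hydrogenation (Kursanov–Parnes reduction) delivers hydride to the protonated ketone, ionises the carbinol to a cation stabilised by the para aryloxy oxygen of ring B and delivers a second hydride, while aryl methyl and diaryl ethers are inert to CF3CO2H.

**Step 15**
Reactants: 21 tri-O-methyl ether
Product: 22 target CNP0290892.0
Conditions: BBr3 (6 equiv), CH2Cl2, −78 °C → rt; ice-water
Reagents that add atoms: none
Why: In BBr3 ether cleavage, bromide attacks the methyl carbon of each boron-bound methoxy group by SN2, whereas the two diaryl ether oxygens carry no sp3 carbon and survive.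

**Compound list**
1 | 2-bromo-6-methoxyphenol | COc1cccc(Br)c1O | starting material
2 | 2-fluorobenzaldehyde | O=Cc1ccccc1F | starting material
3 | 2-(2-bromo-6-methoxyphenoxy)benzaldehyde | COc1cccc(Br)c1Oc1ccccc1C=O | intermediate
4 | 3-hydroxy-4,5-dimethoxybenzaldehyde | COc1cc(C=O)cc(O)c1OC | starting material
5 | 5-(hydroxymethyl)-2,3-dimethoxyphenol | COc1cc(CO)cc(O)c1OC | intermediate
6 | (3-hydroxy-4,5-dimethoxybenzyl)triphenylphosphonium bromide | COc1cc(C[P+](c2ccccc2)(c2ccccc2)c2ccccc2)cc(O)c1OC.[Br-] | intermediate
7 | potassium phenoxide of the benzylidene ylide from 6 (not isolated) | COc1cc(C=P(c2ccccc2)(c2ccccc2)c2ccccc2)cc([O-])c1OC.[K+] | intermediate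
8 | bromostilbene phenol (E/Z mixture) | COc1cc(C=Cc2ccccc2Oc2c(Br)cccc2OC)cc(O)c1OC | intermediate
9 | bibenzyl bromophenol | COc1cc(CCc2ccccc2Oc2c(Br)cccc2OC)cc(O)c1OC | intermediate
10 | acryloyl chloride | C=CC(=O)Cl | starting material
11 | aryl acrylate | C=CC(=O)Oc1cc(CCc2ccccc2Oc2c(Br)cccc2OC)cc(OC)c1OC | intermediate
12 | bromo 2-aryloxybutadiene | C=CC(=C)Oc1cc(CCc2ccccc2Oc2c(Br)cccc2OC)cc(OC)c1OC | intermediate
13 | ring C aryllithium (not isolated) | C=CC(=C)Oc1cc(CCc2ccccc2Oc2c([Li])cccc2OC)cc(OC)c1OC | intermediate
14 | diene 2-arylethanol | C=CC(=C)Oc1cc(CCc2ccccc2Oc2c(CCO)cccc2OC)cc(OC)c1OC | intermediate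
15 | diene arylacetaldehyde | C=CC(=C)Oc1cc(CCc2ccccc2Oc2c(CC=O)cccc2OC)cc(OC)c1OC | intermediate
16 | diene propargylic alcohol (racemic) | C=CC(=C)Oc1cc(CCc2ccccc2Oc2c(CC(O)C#C)cccc2OC)cc(OC)c1OC | intermediate
17 | aryloxydiene–ynone (key-step precursor) | C=CC(=C)Oc1cc(CCc2ccccc2Oc2c(OC)cccc2CC(=O)C#C)cc(OC)c1OC | intermediate
18 | macrocyclic cyclohexa-1,4-dienyl ketone (key-step product) | COc1cc2cc(c1OC)OC1=CCC(=CC1)C(=O)Cc1cccc(OC)c1Oc1ccccc1CC2 | intermediate
19 | macrocyclic aryl ketone | COc1cc2cc(c1OC)Oc1ccc(cc1)C(=O)Cc1cccc(OC)c1Oc1ccccc1CC2 | intermediate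
20 | macrocyclic benzylic carbinol (racemic, not isolated) | COc1cc2cc(c1OC)Oc1ccc(cc1)C(O)Cc1cccc(OC)c1Oc1ccccc1CC2 | intermediate
21 | tri-O-methyl ether of the target | COc1cc2cc(c1OC)Oc1ccc(cc1)CCc1cccc(OC)c1Oc1ccccc1CC2 | intermediate
22 | CNP0290892.0 | Oc1cc2cc(c1O)Oc1ccc(cc1)CCc1cccc(O)c1Oc1ccccc1CC2 | target

**Total step count:** 15. **Longest linear sequence:** 14 (4 → 22, steps 2–15). The branch from 1 runs 13 steps.

**Steps most likely to fail**

1. Step 12 (key step).
   - What may go wrong:
     - intermolecular cycloaddition to oligomers outrunning ring closure;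
     - breakdown of the enol-ether diene, or chloride addition to the ynone, under the aluminium promoter;
     - partial meta orientation;
     - hydrolytic opening of the adduct's enol ether during work-up.
   - Heating 17 without promoter at 1 mM would be only a change of conditions.
   - Fallback: ring B is brought in as a finished arene and the macrocycle is closed at the B–C bridge by cross-coupling. It sets out from phenol 9. SNAr with 4-fluorobenzaldehyde (K2CO3, DMF, 120 °C) should give the 4-aryloxybenzaldehyde F1. Wittig methylenation (Ph3PCH3Br, KOtBu, THF) should give the 4-aryloxystyrene F2. Hydroboration with 9-BBN-H should give the B-alkyl borane F3. F3 is closed onto the ring C bromide by intramolecular B-alkyl Suzuki–Miyaura coupling (Pd(dppf)Cl2, Cs2CO3, DMF/THF/H2O, slow addition). The fallback comes back to the route at tri-O-methyl ether 21.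

2. Step 8.
   - What may go wrong:
     - carbolithiation of the aryloxydiene with loss of phenoxide;
     - anionic oligomerisation of the diene;
     - slow epoxide opening that lets the aryllithium be quenched or butylated.
   - Fallback: the hydroxyethyl arm is installed before the diene and carried under silyl protection. It sets out from phenol 9.
     - n-BuLi (2.2 equiv), then ethylene oxide, should give the phenol alcohol F4.
     - TBSCl and imidazole in DMF should give the bis-silyl ether F5.
     - K2CO3 in MeOH should cleave only the aryl silyl ether to give the phenol silyl ether F6.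
     - Acryloyl chloride 10 and Et3N should give the silyloxy acrylate F7.
     - Cp2TiMe2 in toluene at 70 °C should give the silyloxy diene F8.
     - Bu4NF in THF at 0 °C frees the alcohol.

     The fallback comes back to the route at 14.

3. Step 7.
   - What may go wrong:
     - radical polymerisation of the acrylate at the temperature needed to release the carbene;
     - incomplete methylenation;
     - loss of the acid-sensitive diene while titanium residues are removed.
   - Fallback: the diene is made by addition, reduction and 1,4-elimination instead of carbonyl methylenation. It sets out from phenol 9. Oxa-Michael addition to methyl but-2-ynoate (K2CO3, DMF, 60 °C) should give the (E)-3-aryloxybut-2-enoate F9. Reduction with i-Bu2AlH (CH2Cl2, −78 °C) should give the allylic alcohol F10. MsCl and Et3N at −20 °C should give the allylic mesylate F11. F11 is treated in the same flask with DBU to remove a methyl proton and expel mesylate. The fallback comes back to the route at bromo diene 12.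

**Further compounds**
F1 | step 12 | 4-(5-{2-[2-(2-bromo-6-methoxyphenoxy)phenyl]ethyl}-2,3-dimethoxyphenoxy)benzaldehyde | O=Cc1ccc(cc1)Oc1cc(CCc2ccccc2Oc2c(Br)cccc2OC)cc(OC)c1OC
F2 | step 12 | 4-aryloxystyrene from F1 | C=Cc1ccc(cc1)Oc1cc(CCc2ccccc2Oc2c(Br)cccc2OC)cc(OC)c1OC
F3 | step 12 | B-[2-(4-aryloxyphenyl)ethyl]-9-borabicyclo[3.3.1]nonane from F2 | COc1cccc(Br)c1Oc1ccccc1CCc1cc(OC)c(OC)c(c1)Oc1ccc(CCB2C3CCCC2CCC3)cc1
F4 | step 8 | 5-[2-(2-{2-(2-hydroxyethyl)-6-methoxyphenoxy}phenyl)ethyl]-2,3-dimethoxyphenol | COc1cc(CCc2ccccc2Oc2c(CCO)cccc2OC)cc(O)c1OC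
F5 | step 8 | bis(tert-butyldimethylsilyl) ether of F4 | COc1cc(CCc2ccccc2Oc2c(CCO[Si](C)(C)C(C)(C)C)cccc2OC)cc(O[Si](C)(C)C(C)(C)C)c1OC
F6 | step 8 | phenol with alkyl silyl ether retained | COc1cc(CCc2ccccc2Oc2c(CCO[Si](C)(C)C(C)(C)C)cccc2OC)cc(O)c1OC
F7 | step 8 | acrylate of F6 | C=CC(=O)Oc1cc(CCc2ccccc2Oc2c(CCO[Si](C)(C)C(C)(C)C)cccc2OC)cc(OC)c1OC
F8 | step 8 | 2-aryloxybutadiene silyl ether | C=CC(=C)Oc1cc(CCc2ccccc2Oc2c(CCO[Si](C)(C)C(C)(C)C)cccc2OC)cc(OC)c1OC
F9 | step 7 | methyl (E)-3-aryloxybut-2-enoate from 9 | COC(=O)/C=C(\C)Oc1cc(CCc2ccccc2Oc2c(Br)cccc2OC)cc(OC)c1OC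
F10 | step 7 | (E)-3-aryloxybut-2-en-1-ol | OC/C=C(\C)Oc1cc(CCc2ccccc2Oc2c(Br)cccc2OC)cc(OC)c1OC
F11 | step 7 | (E)-3-aryloxybut-2-enyl methanesulfonate | CS(=O)(=O)OC/C=C(\C)Oc1cc(CCc2ccccc2Oc2c(Br)cccc2OC)cc(OC)c1OC
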